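**Retrosynthetic overview**
1. 18 ⇒ 17 ⇒ 16: the two C3–O operations (Luche reduction, isobutyrylation) come last; the C3 ketone serves as the masked 3β-ol.
2. 16 ⇒ 13: the 8β-acetoxy / methyl ester pair is the opened form of a cis-fused 8β,12-lactone (saponification, O-methylation, acetylation).
3. 13 ⇒ 10: key C8–O bond by a carboxyl-radical 1,5-hydrogen-transfer γ-C–H lactonization of the acrylic acid (new).
4. 10 ⇒ 7: oxidation of the isopropenyl methyl of (+)-α-cyperone to the acrylic acid.
5. 7 ⇒ 1 + 3: ring B is (+)-dihydrocarvone; ring A is closed second by an auxiliary-controlled Michael/aldol annulation with ethyl vinyl ketone; the lactone ring is formed third and opened again.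

Assumption: eudesmane numbering is used for the bicyclic compounds (ring A = C1–C5 and C10, ring B = C5–C10, C11–C13 = side chain on C7, β = face of the C10 methyl). Commercial (+)-dihydrocarvone (C2-epimer mixture from (R)-carvone) is the starting material, since C2 is re-set in step 1.

**Step 1**
Reactants: 1 (+)-dihydrocarvone, (5R)-2-methyl-5-(prop-1-en-2-yl)cyclohexan-1-one; 2 (R)-1-phenylethylamine; 3 ethyl vinyl ketone
Product: 6 (2S,5R)-2-methyl-2-(3-oxopentyl)-5-(prop-1-en-2-yl)cyclohexan-1-one, via dihydrocarvone (R)-1-phenylethyl imine 4 (not isolated), via Michael-adduct imine 5 (not isolated)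
Conditions: 2 (1.1 equiv), p-toluenesulfonic acid (cat.), PhMe, reflux, Dean–Stark; then 3 (1.5 equiv), THF, 40 °C, 3 d; then 10% aq AcOH, rt
Reagents that add atoms: water (O)
Why: d'Angelo deracemizing Michael addition, in which the more substituted secondary enamine tautomer of 4 (both C2 epimers converge) adds to the enone through a compact aza-ene-like transition state on the face anti to the phenyl group, so the (R)-auxiliary sets the quaternary carbon as S (the future C10 β-methyl), and mild acid hydrolysis releases the amine.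

**Step 2**
Reactants: 6 (2S,5R)-2-methyl-2-(3-oxopentyl)-5-(prop-1-en-2-yl)cyclohexan-1-one
Product: 7 (+)-α-cyperone, (4aS,7R)-1,4a-dimethyl-7-(prop-1-en-2-yl)-4,4a,5,6,7,8-hexahydronaphthalen-2(3H)-one
Conditions: NaOMe (0.5 equiv), MeOH, rt → 60 °C
Reagents that add atoms: none
Why: intramolecular aldol condensation (second half of a Robinson annulation) closes ring A through the ethyl-ketone enolate and dehydrates to the tetrasubstituted enone, with no stereocenter touched.

**Step 3**
Reactants: 7 (+)-α-cyperone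
Product: 8 (4aS,7R)-7-(3-hydroxyprop-1-en-2-yl)-1,4a-dimethyl-4,4a,5,6,7,8-hexahydronaphthalen-2(3H)-one
Conditions: SeO2 (0.3 equiv), t-BuOOH (3 equiv), salicylic acid (cat.), CH2Cl2, rt
Reagents that add atoms: selenium dioxide (O=[Se]=O), tert-butyl hydroperoxide (CC(C)(C)OO)
Why: Sharpless-type catalytic SeO2 allylic oxidation (ene reaction then [2,3]-sigmatropic shift) attacks the electron-rich 1,1-disubstituted alkene at its methyl group in preference to the C7 methine, while the conjugated tetrasubstituted alkene is deactivated, so C7 is preserved.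

**Step 4**
Reactants: 8 (4aS,7R)-7-(3-hydroxyprop-1-en-2-yl)-1,4a-dimethyl-4,4a,5,6,7,8-hexahydronaphthalen-2(3H)-one
Product: 10 (7R,10S)-3-oxoeudesma-4,11(13)-dien-12-oic acid, via enal 9 (not isolated)
Conditions: 2,2,6,6-tetramethylpiperidin-1-oxyl (TEMPO, 10 mol%), PhI(OAc)2 (1.1 equiv), CH2Cl2, rt; then NaClO2, NaH2PO4, 2-methylbut-2-ene, t-BuOH/H2O, 0 °C → rt
Reagents that add atoms: sodium chlorite ([Na+].[O-]Cl=O)
Why: oxoammonium oxidation of the primary allylic alcohol followed in the same flask by Pinnick oxidation of the enal, both of which tolerate the electron-poor alkenes and leave the stereocenters alone (any enal already formed in step 3 converges here).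

**Step 5**
Reactants: 10 (7R,10S)-3-oxoeudesma-4,11(13)-dien-12-oic acid
Product: 13 (7R,8R,10R)-3-oxoeudesma-4,11(13)-dien-8β,12-olide, via acyl hypoiodite 11 (not isolated), via 8α-iodo acid 12 (not isolated)
Conditions: PhI(OAc)2 (1.5 equiv), I2 (0.5 equiv), degassed 1,2-dichloroethane (0.02 M), 450 nm LEDs, 25 °C; then aq Na2S2O3/NaHCO3
Reagents that add atoms: none
Why: Proposed new method: hypoiodite-mediated γ-C(sp3)–H lactonization of an α-substituted acrylic acid. PhI(OAc)2/I2 converts the acid into acyl hypoiodite 11, and visible light cleaves its O–I bond to an acryloyloxy radical. This radical should decarboxylate slowly, because loss of CO2 would give a vinyl radical, so 1,5-hydrogen transfer through a six-membered transition state can take a hydrogen from C8. The C6 hydrogens are also reachable and allylic, but they are vinylogously alpha to the C3 ketone and polarity-mismatched toward the electrophilic oxygen radical; both alkenes are electron-poor and should ignore electrophilic iodine. Iodine transfer to the C8 radical on the α face, away from the syn-axial C10 methyl, gives equatorial iodide 12. Intramolecular displacement by the carboxyl oxygen with inversion (the iodide activated by oxidation to a trivalent iodine leaving group) then sets the 8β C–O bond of the cis-fused lactone (8R). The closest known reactions are the PhI(OAc)2/I2 photolactonization of 2-alkylbenzoic acids to phthalides through aroyloxy radicals and the Barton N-iodoamide route to γ-lactones; neither has been shown for alkenoic acids abstracting from an unactivated ring methylene.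

**Step 6**
Reactants: 13 (7R,8R,10R)-3-oxoeudesma-4,11(13)-dien-8β,12-olide
Product: 16 methyl (7R,8R,10R)-8β-acetoxy-3-oxoeudesma-4,11(13)-dien-12-oate, via potassium hydroxy-carboxylate 14 (not isolated), via hydroxy methyl ester 15 (not isolated)
Conditions: KOH (1.05 equiv), THF/H2O, 0 °C → rt, strip to dryness (PhMe azeotrope); MeI (1.5 equiv), DMF, 0 °C → rt, remove excess MeI in vacuo; then Ac2O (5 equiv), pyridine, 4-(dimethylamino)pyridine (20 mol%), 0 °C → rt
Reagents that add atoms: KOH ([K+].[OH-]), iodomethane (CI), acetic anhydride (CC(=O)OC(C)=O)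
Why: lactone saponification by acyl–oxygen cleavage (C8 keeps its configuration), SN2 O-methylation of the carboxylate and immediate nucleophile-catalysed acetylation of the axial 8β-hydroxyl in the same flask, so that hydroxy ester 15 is trapped before it can relactonize, while the enone is inert.

**Step 7**
Reactants: 16 methyl (7R,8R,10R)-8β-acetoxy-3-oxoeudesma-4,11(13)-dien-12-oate
Product: 17 methyl (3S,7R,8R,10R)-8β-acetoxy-3β-hydroxyeudesma-4,11(13)-dien-12-oate
Conditions: NaBH4 (1.0 equiv), CeCl3·7H2O (1.1 equiv), MeOH, −40 °C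
Reagents that add atoms: none
Why: Luche 1,2-reduction, in which hydride adds axially on the α face anti to the C10 β-methyl to give the pseudo-equatorial 3β-alcohol (3S), and the acrylate, acetate and methyl ester are not reduced at this temperature.

**Step 8**
Reactants: 17 methyl (3S,7R,8R,10R)-8β-acetoxy-3β-hydroxyeudesma-4,11(13)-dien-12-oate
Product: 18 methyl (3S,7R,8R,10R)-8β-acetoxy-3β-(2-methylpropanoyloxy)eudesma-4,11(13)-dien-12-oate
Conditions: (i-PrCO)2O (2 equiv), 4-(dimethylamino)pyridine (20 mol%), Et3N, CH2Cl2, 0 °C → rt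
Reagents that add atoms: isobutyric anhydride (CC(C)C(=O)OC(=O)C(C)C)
Why: nucleophile-catalysed (Steglich-type) acylation of the allylic secondary alcohol with retention at C3 gives the target.

**Compound list**
1 | (+)-dihydrocarvone, (5R)-2-methyl-5-(prop-1-en-2-yl)cyclohexan-1-one (commercial C2-epimer mixture, mainly 2R,5R) | C=C(C)[C@H]1CC(=O)C(C)CC1 | starting material
2 | (R)-(+)-1-phenylethylamine | C[C@@H](N)c1ccccc1 | starting material
3 | ethyl vinyl ketone (pent-1-en-3-one) | C=CC(=O)CC | starting material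
4 | (1R)-N-[(5R)-2-methyl-5-(prop-1-en-2-yl)cyclohexylidene]-1-phenylethan-1-amine (imine, in equilibrium with its secondary enamine) | C=C(C)[C@H]1CC(=N[C@H](C)c2ccccc2)C(C)CC1 | intermediate
5 | 1-[(1S,4R)-1-methyl-2-{[(1R)-1-phenylethyl]imino}-4-(prop-1-en-2-yl)cyclohexyl]pentan-3-one | C=C(C)[C@H]1CC(=N[C@H](C)c2ccccc2)[C@](C)(CCC(=O)CC)CC1 | intermediate
6 | (2S,5R)-2-methyl-2-(3-oxopentyl)-5-(prop-1-en-2-yl)cyclohexan-1-one | C=C(C)[C@H]1CC(=O)[C@](C)(CCC(=O)CC)CC1 | intermediate
7 | (+)-α-cyperone, (4aS,7R)-1,4a-dimethyl-7-(prop-1-en-2-yl)-4,4a,5,6,7,8-hexahydronaphthalen-2(3H)-one | C=C(C)[C@H]1CC2=C(C)C(=O)CC[C@]2(C)CC1 | intermediate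
8 | (4aS,7R)-7-(3-hydroxyprop-1-en-2-yl)-1,4a-dimethyl-4,4a,5,6,7,8-hexahydronaphthalen-2(3H)-one (12-hydroxyeudesma-4,11(13)-dien-3-one) | C=C(CO)[C@H]1CC2=C(C)C(=O)CC[C@]2(C)CC1 | intermediate
9 | 2-[(2R,4aS)-4a,8-dimethyl-7-oxo-1,2,3,4,4a,5,6,7-octahydronaphthalen-2-yl]prop-2-enal (3-oxoeudesma-4,11(13)-dien-12-al) | C=C(C=O)[C@H]1CC2=C(C)C(=O)CC[C@]2(C)CC1 | intermediate
10 | 2-[(2R,4aS)-4a,8-dimethyl-7-oxo-1,2,3,4,4a,5,6,7-octahydronaphthalen-2-yl]prop-2-enoic acid ((7R,10S)-3-oxoeudesma-4,11(13)-dien-12-oic acid) | C=C(C(=O)O)[C@H]1CC2=C(C)C(=O)CC[C@]2(C)CC1 | intermediate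
11 | acyl hypoiodite of 10 (O-iodo (7R,10S)-3-oxoeudesma-4,11(13)-dien-12-oate) | C=C(C(=O)OI)[C@H]1CC2=C(C)C(=O)CC[C@]2(C)CC1 | intermediate
12 | (7R,8S,10R)-8α-iodo-3-oxoeudesma-4,11(13)-dien-12-oic acid (iodine equatorial, trans to the C7 side chain) | C=C(C(=O)O)[C@H]1CC2=C(C)C(=O)CC[C@]2(C)C[C@@H]1I | intermediate
13 | (7R,8R,10R)-3-oxoeudesma-4,11(13)-dien-8β,12-olide (cis-fused α-methylene-γ-lactone, lactone oxygen on C8 syn to the C10 methyl) | C=C1[C@H]2CC3=C(C)C(=O)CC[C@]3(C)C[C@H]2OC1=O | intermediate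
14 | potassium (7R,8R,10R)-8β-hydroxy-3-oxoeudesma-4,11(13)-dien-12-oate | C=C(C(=O)[O-])[C@H]1CC2=C(C)C(=O)CC[C@]2(C)C[C@H]1O.[K+] | intermediate
15 | methyl (7R,8R,10R)-8β-hydroxy-3-oxoeudesma-4,11(13)-dien-12-oate | C=C(C(=O)OC)[C@H]1CC2=C(C)C(=O)CC[C@]2(C)C[C@H]1O | intermediate
16 | methyl (7R,8R,10R)-8β-acetoxy-3-oxoeudesma-4,11(13)-dien-12-oate | C=C(C(=O)OC)[C@H]1CC2=C(C)C(=O)CC[C@]2(C)C[C@H]1OC(C)=O | intermediate
17 | methyl (3S,7R,8R,10R)-8β-acetoxy-3β-hydroxyeudesma-4,11(13)-dien-12-oate | C=C(C(=O)OC)[C@H]1CC2=C(C)[C@@H](O)CC[C@]2(C)C[C@H]1OC(C)=O | intermediate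
18 | methyl (3S,7R,8R,10R)-8β-acetoxy-3β-(2-methylpropanoyloxy)eudesma-4,11(13)-dien-12-oate (CNP0127901.1) | C=C(C(=O)OC)[C@H]1CC2=C(C)[C@@H](OC(=O)C(C)C)CC[C@]2(C)C[C@H]1OC(C)=O | target

**Step count**
Total steps: 8. Longest linear sequence: 8 (fully linear from 1).

**Three steps most likely to fail**

Step 5 (the proposed lactonization). The C8-over-C6 selectivity rests on a polarity argument only and is the main risk. Likely failures are hydrogen abstraction at allylic C6 (giving the 6,12-lactone), a trans-fused lactone from the epimeric iodide, or iodination of the enone. The fallback uses known chemistry, sets out from acid 10 and comes back at lactone 13. The acid is converted through its mixed anhydride (isobutyl chloroformate, N-methylmorpholine, THF, −15 °C, then NH3) into the primary amide 2-[(2R,4aS)-4a,8-dimethyl-7-oxo-1,2,3,4,4a,5,6,7-octahydronaphthalen-2-yl]prop-2-enamide F2. Barton N-iodoamide photolysis (Pb(OAc)4, I2, hν, benzene) then generates an amidyl radical that cannot fragment; it abstracts the C8 hydrogen by 1,5-transfer, and the amide oxygen closes onto C8 to give the iminolactone (7R,8R,10R)-12-imino-8β,12-epoxyeudesma-4,11(13)-dien-3-one F3. Dilute aqueous HCl hydrolyses this to 13. This fallback removes the decarboxylation risk but not the C6/C8 competition.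

Step 6 (one-flask opening and acetylation). The hindered axial 8β-hydroxyl of 15 may relactonize faster than it is acetylated. The fallback sets out from lactone 13 (through salt 14) and comes back at 16, protecting the hydroxyl before the ester is made. Salt 14 is bis-silylated (TBSOTf, 2,6-lutidine, CH2Cl2, 0 °C) to tert-butyldimethylsilyl (7R,8R,10R)-8β-(tert-butyldimethylsilyloxy)-3-oxoeudesma-4,11(13)-dien-12-oate F4. K2CO3 in MeOH/THF/H2O cleaves only the silyl ester to (7R,8R,10R)-8β-(tert-butyldimethylsilyloxy)-3-oxoeudesma-4,11(13)-dien-12-oic acid F5, which cannot lactonize. Trimethylsilyldiazomethane (PhMe/MeOH) gives methyl (7R,8R,10R)-8β-(tert-butyldimethylsilyloxy)-3-oxoeudesma-4,11(13)-dien-12-oate F6. Direct silyl-ether-to-acetate exchange (Ac2O, Cu(OTf)2 cat., CH2Cl2, rt) gives 16 without ever liberating the free hydroxy ester.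

Step 3 (SeO2 oxidation). Conversion may be low, or over-oxidation and oxidation next to the ketone may compete. The fallback sets out from 7 and comes back at enal 9, which goes on to 10 in the chlorite stage of step 4. Ene-type allylic chlorination with hypochlorous acid (Ca(OCl)2, solid CO2, CH2Cl2/H2O, 0 °C) gives the allylic chloride (4aS,7R)-7-(3-chloroprop-1-en-2-yl)-1,4a-dimethyl-4,4a,5,6,7,8-hexahydronaphthalen-2(3H)-one F1. Kornblum oxidation (DMSO, NaHCO3, NaI cat., 60 °C) converts F1 into enal 9.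

**Further compounds**
F1 | step 3 | (4aS,7R)-7-(3-chloroprop-1-en-2-yl)-1,4a-dimethyl-4,4a,5,6,7,8-hexahydronaphthalen-2(3H)-one | C=C(CCl)[C@H]1CC2=C(C)C(=O)CC[C@]2(C)CC1
F2 | step 5 | 2-[(2R,4aS)-4a,8-dimethyl-7-oxo-1,2,3,4,4a,5,6,7-octahydronaphthalen-2-yl]prop-2-enamide | C=C(C(N)=O)[C@H]1CC2=C(C)C(=O)CC[C@]2(C)CC1
F3 | step 5 | (7R,8R,10R)-12-imino-8β,12-epoxyeudesma-4,11(13)-dien-3-one (iminolactone) | C=C1[C@H]2CC3=C(C)C(=O)CC[C@]3(C)C[C@H]2OC1=N
F4 | step 6 | tert-butyldimethylsilyl (7R,8R,10R)-8β-(tert-butyldimethylsilyloxy)-3-oxoeudesma-4,11(13)-dien-12-oate | C=C(C(=O)O[Si](C)(C)C(C)(C)C)[C@H]1CC2=C(C)C(=O)CC[C@]2(C)C[C@H]1O[Si](C)(C)C(C)(C)C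
F5 | step 6 | (7R,8R,10R)-8β-(tert-butyldimethylsilyloxy)-3-oxoeudesma-4,11(13)-dien-12-oic acid | C=C(C(=O)O)[C@H]1CC2=C(C)C(=O)CC[C@]2(C)C[C@H]1O[Si](C)(C)C(C)(C)C
F6 | step 6 | methyl (7R,8R,10R)-8β-(tert-butyldimethylsilyloxy)-3-oxoeudesma-4,11(13)-dien-12-oate | C=C(C(=O)OC)[C@H]1CC2=C(C)C(=O)CC[C@]2(C)C[C@H]1O[Si](C)(C)C(C)(C)C
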